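**Retrosynthetic overview**

- Eudesmane numbering is used throughout: ring A = C1–C5 and C10; ring B = C5–C10; C14 = methyl on C10; C15 = methylene on C4; C11–C13 = acrylate on C7; beta = the face of C14.
- Late stage: the triol is unmasked by desilylation; the C1 and C3 hydroxyls come from two Luche reductions of a ring-A 3-methoxy-2-en-1-one, C15 from Lombardo methylenation of the C4 ketone, the C6 ester from Steglich acylation, and the C7 acrylate from a 2-silyloxyethyl arm (oxidation, alpha-methylenation, esterification).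
- Core: an enantioselective Diels–Alder reaction joins 2-methoxy-5-methyl-1,4-benzoquinone (ring A with C14) and a (1E)-1-silyloxy-2-(2-silyloxyethyl)buta-1,3-diene (C6–C9 with C11–C12). It forms C9–C10 and C5–C6 and closes ring B onto ring A; C5 epimerisation then gives the trans-decalin and hydroxyl-directed hydrogenation sets C7.
- Enabling feature: ring A carries oxygen on C1 and C3 and an sp2 carbon at C4, with C1 and C4 para to each other on either side of the C5–C10 fusion bond and a methyl on C10, which is the pattern of a 2-alkoxy-5-methyl-para-quinone. Ring B carries oxygen on C6 next to fusion carbon C5 and a carbon branch on C7, which is the pattern of a 1-oxy-2-alkyl-1,3-diene.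
- Ring order: ring A is present from the start (arene, then quinone); ring B is formed in the key step.

Key step: step 5

Assumption: the quinone face is selected by the BINOL–titanium catalyst; whichever BINOL enantiomer delivers the drawn adduct is used.

**Route**

Step 1
Reactants: 1 4-(tert-butyldimethylsilyloxy)butanal; 2 cyclohexylamine
Product: 3 (E)-N-cyclohexyl-4-(tert-butyldimethylsilyloxy)butan-1-imine
Conditions: MgSO4, Et2O, 0 °C to rt
Reagents that add atoms: none
Why: Condensation of an aldehyde with a primary amine (imine formation) driven by the drying agent; no stereocentre is formed.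

Step 2
Reactants: 3 N-cyclohexyl imine; 4 acetaldehyde
Product: 6 (E)-2-[2-(tert-butyldimethylsilyloxy)ethyl]but-2-enal, via beta-hydroxy imine 5 (not isolated)
Conditions: LiN(iPr)2, THF, −78 °C; then 4, −78 to −20 °C; then aq. oxalic acid, rt
Reagents that add atoms: water (O)
Why: Directed aldol condensation through the metallated imine (Wittig directed aldol): the lithiated aza-enolate adds to acetaldehyde, and acidic hydrolysis of 5 should liberate the aldehyde and dehydrate it to the conjugated enal with the thermodynamic E geometry (formyl trans to methyl).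

Step 3
Reactants: 6 (E)-2-[2-(tert-butyldimethylsilyloxy)ethyl]but-2-enal
Product: 7 (1E)-2-[2-(tert-butyldimethylsilyloxy)ethyl]-1-(triethylsilyloxy)buta-1,3-diene
Conditions: Et3SiOTf, Et3N, Et2O, 0 °C
Reagents that add atoms: triethylsilyl trifluoromethanesulfonate (CC[Si](CC)(CC)OS(=O)(=O)C(F)(F)F)
Why: Silyl dienol ether formation by soft enolisation: O-silylation of the s-trans enal and gamma-deprotonation of the methyl group should give the 1-silyloxy diene with the silyloxy group trans to the vinyl group, as known for tiglic aldehyde.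

Step 4
Reactants: 8 2-methoxy-5-methylphenol
Product: 9 2-methoxy-5-methyl-1,4-benzoquinone
Conditions: O2 (1 atm), Co(salen) (C16H14CoN2O2, cat.), DMF, rt
Reagents that add atoms: dioxygen (O=O)
Why: Cobalt–salen-catalysed aerobic oxidation of a phenol with a free para position to the para-quinone.

Step 5
Reactants: 9 2-methoxy-5-methyl-1,4-benzoquinone; 7 (1E)-silyloxy diene
Product: 10 cis-fused cycloadduct (5βH, 6α-triethylsilyloxy, C14 β)
Conditions: catalyst from BINOL (one enantiomer, that giving 10) and TiCl2(OiPr)2 (20 mol %, preformed over 4 Å MS, decanted), toluene, −40 to 0 °C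
Reagents that add atoms: none
Why: A [4+2] cycloaddition (Diels–Alder reaction) of the electron-rich 1-silyloxy diene 7 with the methyl-bearing double bond of quinone 9, which the titanium centre activates by chelating the quinone carbonyl next to the methoxy carbon together with the methoxy oxygen; the closest known reaction type is the BINOL–titanium-catalysed enantioselective Diels–Alder reaction of 2-methoxy-1,4-benzoquinones with silyloxy dienes. Ring B is closed by suprafacial [4+2] addition across the quinone double bond, C9–C10 and C5–C6 forming in the same event, while ring A (the former quinone) becomes the ene-dione that already carries the C1, C3 and C4 oxygenation. The quaternary C10 configuration is set by the quinone face left open by the BINOL ligand; C5 ends cis to C14 because the addition is suprafacial (corrected in step 6); C6 is set by the endo transition state with the E silyloxy group pointing outward, which places that group anti to H5 and C14. The step needs orientational control (C9 to the methyl-bearing carbon, C6 to the CH carbon), and this is secured because the diene terminus remote from the silyloxy group is the nucleophilic one and the chelated carbonyl has the methyl-bearing carbon as its beta position; chelating Lewis acids are known to preserve this uncatalysed orientation. Site selectivity follows from the methoxy-bearing double bond being a deactivated vinylogous ester.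

Step 6
Reactants: 10 cis-fused cycloadduct
Product: 11 trans-fused ene-dione (5αH)
Conditions: DBU (cat.), toluene, 0 °C to rt
Reagents that add atoms: none
Why: Base-mediated epimerisation through the C4–C5 enolate should convert the kinetic cis adduct into the thermodynamically favoured trans-fused isomer (H5 alpha, anti to C14), as in the cis-to-trans equilibration of angularly methylated decalin-1,4-diones and of 4-oxo-5β-steroids; the pseudo-equatorial silyloxy group is poorly aligned for beta-elimination.

Step 7
Reactants: 11 trans-fused ene-dione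
Product: 12 6α-hydroxy ene-dione
Conditions: HF·pyridine, pyridine, THF, 0 °C
Reagents that add atoms: none
Why: Fluoride-mediated desilylation; under buffered HF·pyridine the secondary triethylsilyl ether should be cleaved much faster than the primary tert-butyldimethylsilyl ether.

Step 8
Reactants: 12 6α-hydroxy ene-dione
Product: 13 saturated 6α-hydroxy ene-dione (7αH)
Conditions: H2 (1 atm), [Ir(cod)(PCy3)(py)]PF6 (5 mol %), CH2Cl2, rt
Reagents that add atoms: none
Why: Hydroxyl-directed homogeneous hydrogenation: the cationic iridium catalyst binds the C6 alpha-hydroxyl and should deliver H2 to the alpha face of the C7=C8 double bond (also the face opposite C14), setting C7 with H alpha and the side chain beta, trans to the C6 oxygen; the electron-poor, undirected ene-dione double bond should survive.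

Step 9
Reactants: 13 saturated 6α-hydroxy ene-dione
Product: 14 6α-hydroxy-4(15)-methylene dienone
Conditions: Zn, CH2Br2, TiCl4, THF/CH2Cl2, 0 °C to rt
Reagents that add atoms: dibromomethane (BrCBr)
Why: Lombardo methylenation: the non-basic Zn/CH2Br2/TiCl4 reagent should convert the more electrophilic C4 ketone into the exocyclic methylene without enolisation, while the vinylogous ester carbonyl at C1 does not react.

Step 10
Reactants: 15 methyl 2-(hydroxymethyl)acrylate
Product: 16 methyl 2-[(tert-butyldiphenylsilyloxy)methyl]acrylate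
Conditions: tBuPh2SiCl, imidazole, CH2Cl2, 0 °C to rt
Reagents that add atoms: tert-butyl(chloro)diphenylsilane (CC(C)(C)[Si](Cl)(c1ccccc1)c1ccccc1)
Why: Standard silylation of a primary alcohol.

Step 11
Reactants: 16 methyl 2-[(tert-butyldiphenylsilyloxy)methyl]acrylate
Product: 17 2-[(tert-butyldiphenylsilyloxy)methyl]acrylic acid
Conditions: LiOH, THF/H2O, 0 °C; then 1 M HCl to pH 3
Reagents that add atoms: lithium hydroxide ([Li+].[OH-])
Why: Saponification of the methyl ester; the silyl ether is stable to aqueous LiOH at 0 °C.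

Step 12
Reactants: 14 6α-hydroxy-4(15)-methylene dienone; 17 2-[(tert-butyldiphenylsilyloxy)methyl]acrylic acid
Product: 18 C6 acrylate ester with 12-silyloxy arm
Conditions: DCC, DMAP, CH2Cl2, 0 °C to rt
Reagents that add atoms: none
Why: Steglich esterification of the only free hydroxyl (equatorial C6–OH); the C6 configuration is untouched.

Step 13
Reactants: 18 C6 acrylate ester with 12-silyloxy arm
Product: 19 C6 acrylate ester with 12-hydroxy arm
Conditions: HF·pyridine, pyridine, THF, 0 °C to rt
Reagents that add atoms: none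
Why: Selective desilylation; the primary tert-butyldimethylsilyl ether should be removed while the more robust tert-butyldiphenylsilyl ether stays.

Step 14
Reactants: 19 C6 acrylate ester with 12-hydroxy arm
Product: 21 11(13)-en-12-al, via aldehyde 20 (not isolated)
Conditions: Dess–Martin periodinane, CH2Cl2, 0 °C to rt; then CH2=NMe2+ I−, Et3N, CH2Cl2, rt
Reagents that add atoms: dimethylmethyleneiminium iodide (C[N+](C)=C.[I-])
Why: Dess–Martin oxidation to the aldehyde, then Mannich-type alpha-methylenation (aminomethylation and beta-elimination of dimethylamine) should give the 2-substituted acrolein under conditions that leave the esters and the C7 stereocentre alone.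

Step 15
Reactants: 21 11(13)-en-12-al
Product: 23 methyl 11(13)-en-12-oate, via carboxylic acid 22 (not isolated)
Conditions: NaClO2, NaH2PO4, 2-methyl-2-butene, tBuOH/H2O, 0 °C to rt; then Me3SiCHN2, toluene/MeOH, 0 °C
Reagents that add atoms: sodium chlorite ([Na+].[O-]Cl=O); trimethylsilyldiazomethane (C[Si](C)(C)C=[N+]=[N-])
Why: Pinnick oxidation of the enal to the acrylic acid, then methyl ester formation with trimethylsilyldiazomethane, both mild enough for the dienone and the acrylates.

Step 16
Reactants: 23 methyl 11(13)-en-12-oate (1-oxo)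
Product: 24 1β-hydroxy dienol ether
Conditions: NaBH4, CeCl3·7H2O, MeOH, −20 to 0 °C
Reagents that add atoms: none
Why: Luche 1,2-reduction of the vinylogous ester carbonyl; hydride should attack from the alpha face, anti to the axial C14 methyl on the neighbouring carbon, giving the 1β (equatorial) alcohol, while the acrylate esters are not reduced under these conditions.

Step 17
Reactants: 24 1β-hydroxy dienol ether
Product: 25 1β-triethylsilyloxy dienol ether
Conditions: Et3SiOTf, 2,6-lutidine, CH2Cl2, −78 °C
Reagents that add atoms: triethylsilyl trifluoromethanesulfonate (CC[Si](CC)(CC)OS(=O)(=O)C(F)(F)F)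
Why: Silylation of the allylic alcohol, which suppresses ionisation at C1 (loss of the C1 oxygen by allylic transposition) in the next step.

Step 18
Reactants: 25 1β-triethylsilyloxy dienol ether
Product: 26 3-oxo-4(15)-ene
Conditions: oxalic acid (cat.), THF/H2O, 0 °C to rt
Reagents that add atoms: water (O)
Why: Mild acid hydrolysis of the 2-methoxy-1,3-diene: protonation at C2 gives the conjugated oxocarbenium ion, which water converts into the alpha-methylene ketone with the beta-silyloxy group retained.

Step 19
Reactants: 26 3-oxo-4(15)-ene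
Product: 27 3β-hydroxy-1β-triethylsilyloxy diester
Conditions: NaBH4, CeCl3·7H2O, MeOH, −78 °C
Reagents that add atoms: none
Why: Luche 1,2-reduction of the exocyclic enone; axial hydride attack from the alpha face of the chair should give the equatorial 3β alcohol, syn to the C1 oxygen.

Step 20
Reactants: 27 3β-hydroxy-1β-triethylsilyloxy diester
Product: 28 methyl 1β,3β-dihydroxy-6α-[2-(hydroxymethyl)acryloyloxy]eudesma-4(15),11(13)-dien-12-oate (CNP0247525.1)
Conditions: HF·pyridine, THF, 0 °C to rt
Reagents that add atoms: none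
Why: Global desilylation under acidic fluoride conditions, which should remove both silyl groups without acyl migration or conjugate addition to the acrylates.

**Compound list**

1 | 4-(tert-butyldimethylsilyloxy)butanal | CC(C)(C)[Si](C)(C)OCCCC=O | starting material
2 | cyclohexylamine | NC1CCCCC1 | starting material
3 | (E)-N-cyclohexyl-4-(tert-butyldimethylsilyloxy)butan-1-imine | CC(C)(C)[Si](C)(C)OCCC/C=N/C1CCCCC1 | intermediate
4 | acetaldehyde | CC=O | starting material
5 | N-cyclohexyl imine of 2-[2-(tert-butyldimethylsilyloxy)ethyl]-3-hydroxybutanal (aldol adduct, diastereomer mixture) | CC(O)C(CCO[Si](C)(C)C(C)(C)C)/C=N/C1CCCCC1 | intermediate (not isolated)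
6 | (E)-2-[2-(tert-butyldimethylsilyloxy)ethyl]but-2-enal | C/C=C(/C=O)CCO[Si](C)(C)C(C)(C)C | intermediate
7 | (1E)-2-[2-(tert-butyldimethylsilyloxy)ethyl]-1-(triethylsilyloxy)buta-1,3-diene | C=C/C(CCO[Si](C)(C)C(C)(C)C)=C/O[Si](CC)(CC)CC | intermediate
8 | 2-methoxy-5-methylphenol | COc1ccc(C)cc1O | starting material
9 | 2-methoxy-5-methyl-1,4-benzoquinone | COC1=CC(=O)C(C)=CC1=O | intermediate
10 | 12-(tert-butyldimethylsilyloxy)-3-methoxy-6α-(triethylsilyloxy)-13,15-dinor-5βH-eudesma-2,7-diene-1,4-dione (cis-fused, C14 β) | CC[Si](CC)(CC)O[C@@H]1[C@@H]2C(=O)C(OC)=CC(=O)[C@]2(C)CC=C1CCO[Si](C)(C)C(C)(C)C | intermediate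
11 | 12-(tert-butyldimethylsilyloxy)-3-methoxy-6α-(triethylsilyloxy)-13,15-dinor-5αH-eudesma-2,7-diene-1,4-dione (trans-fused) | CC[Si](CC)(CC)O[C@@H]1[C@H]2C(=O)C(OC)=CC(=O)[C@]2(C)CC=C1CCO[Si](C)(C)C(C)(C)C | intermediate
12 | 12-(tert-butyldimethylsilyloxy)-6α-hydroxy-3-methoxy-13,15-dinor-5αH-eudesma-2,7-diene-1,4-dione | O[C@@H]1[C@H]2C(=O)C(OC)=CC(=O)[C@]2(C)CC=C1CCO[Si](C)(C)C(C)(C)C | intermediate
13 | 12-(tert-butyldimethylsilyloxy)-6α-hydroxy-3-methoxy-13,15-dinor-5αH,7αH-eudesm-2-ene-1,4-dione | O[C@@H]1[C@H]2C(=O)C(OC)=CC(=O)[C@]2(C)CC[C@H]1CCO[Si](C)(C)C(C)(C)C | intermediate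
14 | 12-(tert-butyldimethylsilyloxy)-6α-hydroxy-3-methoxy-13-nor-5αH,7αH-eudesma-2,4(15)-dien-1-one | O[C@@H]1[C@H]2C(=C)C(OC)=CC(=O)[C@]2(C)CC[C@H]1CCO[Si](C)(C)C(C)(C)C | intermediate
15 | methyl 2-(hydroxymethyl)acrylate | C=C(CO)C(=O)OC | starting material
16 | methyl 2-[(tert-butyldiphenylsilyloxy)methyl]acrylate | C=C(CO[Si](c1ccccc1)(c1ccccc1)C(C)(C)C)C(=O)OC | intermediate
17 | 2-[(tert-butyldiphenylsilyloxy)methyl]acrylic acid | C=C(CO[Si](c1ccccc1)(c1ccccc1)C(C)(C)C)C(=O)O | intermediate
18 | 12-(tert-butyldimethylsilyloxy)-3-methoxy-1-oxo-13-nor-5αH,7αH-eudesma-2,4(15)-dien-6α-yl 2-[(tert-butyldiphenylsilyloxy)methyl]acrylate | C=C(CO[Si](c3ccccc3)(c4ccccc4)C(C)(C)C)C(=O)O[C@@H]1[C@H]2C(=C)C(OC)=CC(=O)[C@]2(C)CC[C@H]1CCO[Si](C)(C)C(C)(C)C | intermediate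
19 | 12-hydroxy-3-methoxy-1-oxo-13-nor-5αH,7αH-eudesma-2,4(15)-dien-6α-yl 2-[(tert-butyldiphenylsilyloxy)methyl]acrylate | C=C(CO[Si](c3ccccc3)(c4ccccc4)C(C)(C)C)C(=O)O[C@@H]1[C@H]2C(=C)C(OC)=CC(=O)[C@]2(C)CC[C@H]1CCO | intermediate
20 | 3-methoxy-1,12-dioxo-13-nor-5αH,7αH-eudesma-2,4(15)-dien-6α-yl 2-[(tert-butyldiphenylsilyloxy)methyl]acrylate (12-aldehyde) | C=C(CO[Si](c3ccccc3)(c4ccccc4)C(C)(C)C)C(=O)O[C@@H]1[C@H]2C(=C)C(OC)=CC(=O)[C@]2(C)CC[C@H]1CC=O | intermediate (not isolated)
21 | 3-methoxy-1,12-dioxo-5αH,7αH-eudesma-2,4(15),11(13)-trien-6α-yl 2-[(tert-butyldiphenylsilyloxy)methyl]acrylate (12-enal) | C=C(CO[Si](c3ccccc3)(c4ccccc4)C(C)(C)C)C(=O)O[C@@H]1[C@H]2C(=C)C(OC)=CC(=O)[C@]2(C)CC[C@H]1C(=C)C=O | intermediate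
22 | 6α-{2-[(tert-butyldiphenylsilyloxy)methyl]acryloyloxy}-3-methoxy-1-oxo-5αH,7αH-eudesma-2,4(15),11(13)-trien-12-oic acid | C=C(CO[Si](c3ccccc3)(c4ccccc4)C(C)(C)C)C(=O)O[C@@H]1[C@H]2C(=C)C(OC)=CC(=O)[C@]2(C)CC[C@H]1C(=C)C(=O)O | intermediate (not isolated)
23 | methyl 6α-{2-[(tert-butyldiphenylsilyloxy)methyl]acryloyloxy}-3-methoxy-1-oxo-5αH,7αH-eudesma-2,4(15),11(13)-trien-12-oate | C=C(CO[Si](c3ccccc3)(c4ccccc4)C(C)(C)C)C(=O)O[C@@H]1[C@H]2C(=C)C(OC)=CC(=O)[C@]2(C)CC[C@H]1C(=C)C(=O)OC | intermediate
24 | methyl 6α-{2-[(tert-butyldiphenylsilyloxy)methyl]acryloyloxy}-1β-hydroxy-3-methoxy-5αH,7αH-eudesma-2,4(15),11(13)-trien-12-oate | C=C(CO[Si](c3ccccc3)(c4ccccc4)C(C)(C)C)C(=O)O[C@@H]1[C@H]2C(=C)C(OC)=C[C@@H](O)[C@]2(C)CC[C@H]1C(=C)C(=O)OC | intermediate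
25 | methyl 6α-{2-[(tert-butyldiphenylsilyloxy)methyl]acryloyloxy}-3-methoxy-1β-(triethylsilyloxy)-5αH,7αH-eudesma-2,4(15),11(13)-trien-12-oate | C=C(CO[Si](c3ccccc3)(c4ccccc4)C(C)(C)C)C(=O)O[C@@H]1[C@H]2C(=C)C(OC)=C[C@@H](O[Si](CC)(CC)CC)[C@]2(C)CC[C@H]1C(=C)C(=O)OC | intermediate
26 | methyl 6α-{2-[(tert-butyldiphenylsilyloxy)methyl]acryloyloxy}-3-oxo-1β-(triethylsilyloxy)-5αH,7αH-eudesma-4(15),11(13)-dien-12-oate | C=C(CO[Si](c3ccccc3)(c4ccccc4)C(C)(C)C)C(=O)O[C@@H]1[C@H]2C(=C)C(=O)C[C@@H](O[Si](CC)(CC)CC)[C@]2(C)CC[C@H]1C(=C)C(=O)OC | intermediate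
27 | methyl 6α-{2-[(tert-butyldiphenylsilyloxy)methyl]acryloyloxy}-3β-hydroxy-1β-(triethylsilyloxy)-5αH,7αH-eudesma-4(15),11(13)-dien-12-oate | C=C(CO[Si](c3ccccc3)(c4ccccc4)C(C)(C)C)C(=O)O[C@@H]1[C@H]2C(=C)[C@@H](O)C[C@@H](O[Si](CC)(CC)CC)[C@]2(C)CC[C@H]1C(=C)C(=O)OC | intermediate
28 | methyl 1β,3β-dihydroxy-6α-[2-(hydroxymethyl)acryloyloxy]-5αH,7αH-eudesma-4(15),11(13)-dien-12-oate (CNP0247525.1) | C=C(CO)C(=O)O[C@@H]1[C@H]2C(=C)[C@@H](O)C[C@@H](O)[C@]2(C)CC[C@H]1C(=C)C(=O)OC | target

**Step count and risks**

Total step count: 20. Longest linear sequence: 17 steps (steps 1–3, 5–9, 12–20).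

Steps most likely to fail:

1. Step 5. Facial control by the catalyst may be insufficient at the methyl-bearing double bond, or desilylative Mukaiyama–Michael addition may compete with cycloaddition. Fallback with auxiliary control, setting out from enal 6 and quinone 9: the potassium dienolate of 6 (KN(SiMe3)2, THF, −78 °C) is O-acylated with (S)-O-methylmandeloyl chloride to give the (1E)-dienyl (S)-O-methylmandelate F1. Uncatalysed cycloaddition with 9 (toluene, 80 °C) keeps the inherent orientation and endo preference, and the two facial adducts are now diastereomers that can be separated, giving the cis-fused mandelate adduct F2. DBU equilibration gives the trans-fused mandelate F3, and mild methanolysis (K2CO3, MeOH, 0 °C) removes the auxiliary and returns to the route at 12.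

2. Step 6. Equilibration to the trans isomer may stall, or beta-elimination of the silyloxy group may take over from the enolate. Fallback by changing the order and the mechanism, setting out from 10: desilylation (HF·pyridine, pyridine, THF, 0 °C) gives the cis-fused allylic alcohol F4. Hydroxyl-directed hydrogenation ([Ir(cod)(PCy3)(py)]PF6, H2) gives the cis-fused saturated hydroxy ketone F5. C5 is then equilibrated by acid-catalysed enolisation (p-TsOH cat., benzene, rt), where the chair trans-decalin with all ring-B substituents equatorial and the O–H···O=C hydrogen bond should favour the trans isomer and no enolate is available for elimination. The route is rejoined at 13.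

3. Step 9. Methylenation at the hindered, conjugated C4 carbonyl may be sluggish, or the beta-hydroxy ketone may undergo retro-aldol cleavage under the Lewis-acidic conditions. Fallback by Peterson olefination, setting out from 13: addition of Me3SiCH2Li/CeCl3 (THF, −78 °C) to the C4 ketone gives the beta-hydroxysilane F6, and syn-elimination with KH (THF, 0 °C to rt) returns to the route at 14.

Further compounds
F1 | step 5 | (1E)-2-[2-(tert-butyldimethylsilyloxy)ethyl]buta-1,3-dien-1-yl (S)-2-methoxy-2-phenylacetate | C=C/C(CCO[Si](C)(C)C(C)(C)C)=C/OC(=O)[C@@H](OC)c1ccccc1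
F2 | step 5 | cis-fused cycloadduct (5βH) with a 6α-(S)-O-methylmandelate in place of the silyl ether | CO[C@@H](c3ccccc3)C(=O)O[C@@H]1[C@@H]2C(=O)C(OC)=CC(=O)[C@]2(C)CC=C1CCO[Si](C)(C)C(C)(C)C
F3 | step 5 | trans-fused 6α-(S)-O-methylmandelate (5αH) | CO[C@@H](c3ccccc3)C(=O)O[C@@H]1[C@H]2C(=O)C(OC)=CC(=O)[C@]2(C)CC=C1CCO[Si](C)(C)C(C)(C)C
F4 | step 6 | 12-(tert-butyldimethylsilyloxy)-6α-hydroxy-3-methoxy-13,15-dinor-5βH-eudesma-2,7-diene-1,4-dione (cis-fused) | O[C@@H]1[C@@H]2C(=O)C(OC)=CC(=O)[C@]2(C)CC=C1CCO[Si](C)(C)C(C)(C)C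
F5 | step 6 | 12-(tert-butyldimethylsilyloxy)-6α-hydroxy-3-methoxy-13,15-dinor-5βH,7αH-eudesm-2-ene-1,4-dione (cis-fused) | O[C@@H]1[C@@H]2C(=O)C(OC)=CC(=O)[C@]2(C)CC[C@H]1CCO[Si](C)(C)C(C)(C)C
F6 | step 9 | 12-(tert-butyldimethylsilyloxy)-4,6α-dihydroxy-3-methoxy-4-(trimethylsilylmethyl)-13,15-dinor-5αH,7αH-eudesm-2-en-1-one (C4 configuration not defined) | O[C@@H]1[C@H]2C(O)(C[Si](C)(C)C)C(OC)=CC(=O)[C@]2(C)CC[C@H]1CCO[Si](C)(C)C(C)(C)C
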